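**Retrosynthetic overview**
- Target ⇒ O–CH3 disconnection at one of the two ketone-flanked oxygens, giving the symmetric 2,4,6-trihydroxy-3,5-diprenylbenzophenone plus methylboronic acid. This chelation-directed C–O bond formation is the key step and decides which of the three OH groups carries the methyl.
- The diprenyl triphenol ⇒ 2,4,6-trihydroxybenzophenone + 2 prenyl bromide (double C-prenylation of the phenolate).
- 2,4,6-Trihydroxybenzophenone ⇒ phloroglucinol + benzoyl chloride (Friedel–Crafts acylation).
- No ring is constructed: both benzene rings are bought. The order of events is acylation, C-prenylation, O-methylation.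

Assumption: the target has no stereocentre and no stereogenic double bond (both alkenes end in CMe2), so it is achiral and "single enantiomer" is read as the single constitutional isomer drawn. Prenyl = 3-methylbut-2-en-1-yl.

**Step 1**
Reactants: 1 phloroglucinol; 2 benzoyl chloride
Product: 3 2,4,6-trihydroxybenzophenone
Conditions: AlCl3 (4 equiv), PhNO2, rt → 65 °C; ice/2 M HCl quench
Reagents that add atoms: benzoyl chloride, O=C(Cl)c1ccccc1
Why: Friedel–Crafts acylation of a very electron-rich arene whose three CH positions are equivalent, so there is no regiochemical issue, and the first benzoyl group (held as an aluminium chelate) deactivates the ring against a second acylation.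

**Step 2**
Reactants: 3 2,4,6-trihydroxybenzophenone; 4 prenyl bromide
Product: 6 2,4,6-trihydroxy-3,5-diprenylbenzophenone, via 3-prenyl-2,4,6-trihydroxybenzophenone 5 (not isolated)
Conditions: prenyl bromide (2.1 equiv), 5% aq. KOH, 0 °C, 2 h; then 1 M HCl to pH 3, SiO2 chromatography
Reagents that add atoms: prenyl bromide, CC(C)=CCBr
Why: Phenolate C-alkylation (SN2 at the allylic bromide): in water the phenoxide oxygens are hydrogen-bonded, so the soft electrophile is taken by the ring carbons that lie between two oxyanions, first one (5) and then the other, as is established for acylphloroglucinols.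

**Step 3**
Reactants: 6 2,4,6-trihydroxy-3,5-diprenylbenzophenone; 7 methylboronic acid
Product: 10 2,4-dihydroxy-6-methoxy-3,5-diprenylbenzophenone, via divalent copper aryloxide chelate 8 (not isolated), via trivalent methylcopper aryloxide 9 (not isolated)
Conditions: Cu(OAc)2 (2.2 equiv), pyridine (4 equiv), MeB(OH)2 (1.3 equiv, in three portions), ClCH2CH2Cl, 70 °C, argon, dark, stopped at ca. 85% conversion of 6; aq. NH4Cl wash
Reagents that add atoms: methylboronic acid, CB(O)O
Why: Proposed new method: a chelation-directed Chan–Lam-type O-methylation in which the substrate itself picks the oxygen. The 2-hydroxyaryl ketone unit of 6 is an acetylacetonate-like O,O-ligand, so Cu(OAc)2 is bound at a ketone-flanked phenoxide (8) and not at the para oxygen, which is monodentate and screened by two prenyl groups. Acetate-bridged boron-to-copper methyl transfer and one-electron oxidation by the second Cu(OAc)2 give 9, and three-centre C–O reductive elimination puts the methyl on the copper-bound oxygen, the opposite of the para selectivity expected from SN2 reagents (MeI/K2CO3, CH2N2) on acylphloroglucinols. The two ketone-flanked OH groups of 6 are equivalent by symmetry, so either gives 10; the ring has no free CH for oxidative phenol coupling, and running without O2 (copper as the stoichiometric oxidant, more than 2 Cu per substrate to avoid an inert bis-aryloxide complex) spares the prenyl alkenes. The closest known reaction type is the Chan–Lam oxidative copper-mediated O-methylation of simple phenols with methylboronic acid, which has not been used to choose one OH among several by chelation.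

**Compound list**
1 | phloroglucinol (benzene-1,3,5-triol) | Oc1cc(O)cc(O)c1 | starting material
2 | benzoyl chloride | O=C(Cl)c1ccccc1 | starting material
3 | 2,4,6-trihydroxybenzophenone | O=C(c1ccccc1)c1c(O)cc(O)cc1O | intermediate
4 | prenyl bromide (1-bromo-3-methylbut-2-ene) | CC(C)=CCBr | starting material
5 | 3-prenyl-2,4,6-trihydroxybenzophenone (not isolated) | CC(C)=CCc1c(O)cc(O)c(C(=O)c2ccccc2)c1O | intermediate
6 | 2,4,6-trihydroxy-3,5-diprenylbenzophenone (clusiaphenone B; prenyls on the two carbons between OH groups) | CC(C)=CCc1c(O)c(CC=C(C)C)c(O)c(C(=O)c2ccccc2)c1O | intermediate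
7 | methylboronic acid | CB(O)O | starting material
8 | divalent copper aryloxide chelate of 6 (Cu bound to a ketone-flanked phenoxide and carrying acetate; ketone oxygen and pyridine also on copper, dative bonds not drawn; not isolated) | CC(C)=CCc1c(O)c(CC=C(C)C)c(O)c(C(=O)c2ccccc2)c1O[Cu]OC(C)=O | intermediate
9 | trivalent methylcopper aryloxide (same aryloxide with methyl and acetate on copper; not isolated) | CC(C)=CCc1c(O)c(CC=C(C)C)c(O)c(C(=O)c2ccccc2)c1O[Cu](C)OC(C)=O | intermediate
10 | 2,4-dihydroxy-6-methoxy-3,5-diprenylbenzophenone (achiral) | COc1c(CC=C(C)C)c(O)c(CC=C(C)C)c(O)c1C(=O)c1ccccc1 | target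

**Totals**
Total steps: 3 (two if 3 is bought rather than made). Longest linear sequence: 3.

**Steps most likely to fail**

1. Step 3 (the new methylation). The risks are that the copper does not discriminate well enough and some 4-O-methyl isomer forms, that the second ketone-flanked OH is also methylated, or that divalent copper slowly oxidises the electron-rich triphenol. The product is easy to tell apart: 10 is unsymmetrical (two different prenyl groups, one chelated OH near 12–13 ppm), while the 4-O-methyl isomer is symmetric.
Fallback with known chemistry, setting out from 6 and coming back at 10: MOMCl (2.3 equiv), i-Pr2NEt, CH2Cl2, 0 °C → rt protects the para OH and one ketone-flanked OH. The last OH is held back by its hydrogen bond to the ketone, which gives 2-hydroxy-4,6-bis(methoxymethoxy)-3,5-diprenylbenzophenone F1. MeI, K2CO3, acetone at reflux then methylates the only OH left to give 2-methoxy-4,6-bis(methoxymethoxy)-3,5-diprenylbenzophenone F2. Finally 3 M HCl in MeOH at rt–40 °C, conditions that ortho-prenyl phenols normally tolerate, removes both MOM groups and gives 10.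

2. Step 2 (double C-prenylation). Mono-, tri- and O-prenylated by-products keep the yield modest, about 35–40% expected.
Fallback that replaces direct alkylation by rearrangement and metathesis, setting out from 3 and coming back at 6: allyl bromide (2.2 equiv), K2CO3, acetone at reflux gives 2,4-bis(allyloxy)-6-hydroxybenzophenone F3. A double aromatic Claisen rearrangement (N,N-diethylaniline, 195 °C) moves both allyl groups to the two ring CH positions, an allyl that arrives at an occupied carbon being passed on by a Cope shift, and gives 3,5-diallyl-2,4,6-trihydroxybenzophenone F4. Double cross-metathesis with excess 2-methyl-2-butene (second-generation Grubbs catalyst, 5 mol %, CH2Cl2, 40 °C) turns each allyl into prenyl and gives 6.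

3. Step 1 (Friedel–Crafts benzoylation). O-benzoylation or over-acylation can lower the yield.
Fallback that changes the electrophile, setting out from 1 and coming back at 3: a Houben–Hoesch reaction with benzonitrile, ZnCl2 and dry HCl in Et2O at 0 °C precipitates 2,4,6-trihydroxybenzophenone iminium chloride F5, and boiling water hydrolyses it to 3.

**Further compounds**
F1 | step 3 | 2-hydroxy-4,6-bis(methoxymethoxy)-3,5-diprenylbenzophenone | COCOc1c(CC=C(C)C)c(OCOC)c(CC=C(C)C)c(O)c1C(=O)c1ccccc1
F2 | step 3 | 2-methoxy-4,6-bis(methoxymethoxy)-3,5-diprenylbenzophenone | COCOc1c(CC=C(C)C)c(OCOC)c(CC=C(C)C)c(OC)c1C(=O)c1ccccc1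
F3 | step 2 | 2,4-bis(allyloxy)-6-hydroxybenzophenone | C=CCOc1cc(OCC=C)c(C(=O)c2ccccc2)c(O)c1
F4 | step 2 | 3,5-diallyl-2,4,6-trihydroxybenzophenone | C=CCc1c(O)c(CC=C)c(O)c(C(=O)c2ccccc2)c1O
F5 | step 1 | 2,4,6-trihydroxybenzophenone iminium chloride | [NH2+]=C(c1ccccc1)c1c(O)cc(O)cc1O.[Cl-]
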